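Ring B is not brought in as an arene but built on the finished chromanone. Its vicinal methoxy groups on C3' and C4' and its link from C1' to C2 map onto 2,3-dimethoxybuta-1,3-diene (C2' to C5') plus an ethynyl group on C2 (C1' and C6'). One cobalt-catalysed alkyne–diene [4+2] cycloaddition forms C1'–C2' and C5'–C6' and closes ring B as a 1,4-cyclohexadiene, which DDQ then aromatises. The precursor is (2S)-2-ethynyl-5,6,7-trimethoxychroman-4-one; its single stereocentre C2 is set beforehand by copper-catalysed enantioselective alkynylation of 5,6,7-trimethoxychromone and is left untouched by the neutral ring construction.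

Key step: step 5

Assumption: the hand of the chiral ligand in step 3 is taken to be the one whose sense of induction places the acetylide on the Re face of C2 of the benzopyrylium ion (priorities O1 > C3 > H), the face that leads to 2S; the configuration is to be confirmed on 12 by chiroptical comparison with the (2S)-flavanone series.

Step 1
Reactants: 1 3,4,5-trimethoxyphenol
Product: 2 1-(6-hydroxy-2,3,4-trimethoxyphenyl)ethan-1-one
Conditions: AcOH, BF3·OEt2, 85 °C; then H2O
Reagents that add atoms: acetic acid, CC(=O)O
Why: This boron-trifluoride-promoted Friedel–Crafts C-acetylation (possibly through the aryl acetate and a Fries shift) can only go ortho to the hydroxyl, since C2 and C6 are the sole free and equivalent ring positions, and chelation of the ortho-hydroxy ketone by boron should stop a second acylation.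

Step 2
Reactants: 2 1-(6-hydroxy-2,3,4-trimethoxyphenyl)ethan-1-one
Product: 4 5,6,7-trimethoxy-4H-chromen-4-one, via enaminone 3 (not isolated)
Conditions: Me2NCH(OMe)2, toluene, 100 °C; then conc. HCl, CH2Cl2, 40 °C
Reagents that add atoms: N,N-dimethylformamide dimethyl acetal, COC(OC)N(C)C
Why: Condensation of the methyl ketone with the amide acetal gives enaminone 3, and under acid the phenol adds to its β-carbon and dimethylamine is expelled (enaminone route to chromones, a conjugate addition–elimination), which closes ring C without creating a stereocentre.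

Step 3
Reactants: 4 5,6,7-trimethoxy-4H-chromen-4-one; 5 trimethylsilylacetylene
Product: 8 (2S)-5,6,7-trimethoxy-2-[(trimethylsilyl)ethynyl]chroman-4-one, via 4-silyloxybenzopyrylium triflate 6 (not isolated), via silyl enol ether 7 (not isolated)
Conditions: TBSOTf (1.2 equiv), CH2Cl2, 40 °C; then 5, CuI (5 mol%), StackPhos (6 mol%), iPr2NEt, toluene, −40 °C; then 2 M HCl, THF, 0 °C
Reagents that add atoms: none
Why: O-Silylation turns the chromone into the aromatic 4-silyloxybenzopyrylium ion 6, and the monovalent copper acetylide of 5, held in the pocket of the axially chiral P,N ligand, adds to C2 of this cation on its Re face (copper-catalysed enantioselective alkynylation of benzopyrylium ions), so that the ligand sets C2 as S, after which dilute acid hydrolyses silyl enol ether 7 to the ketone and leaves the C-silyl group in place.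

Step 4
Reactants: 8 (2S)-5,6,7-trimethoxy-2-[(trimethylsilyl)ethynyl]chroman-4-one
Product: 9 (2S)-2-ethynyl-5,6,7-trimethoxychroman-4-one
Conditions: TBAF, AcOH (1:1), THF, −20 → 0 °C
Reagents that add atoms: none
Why: Buffered fluoride attacks silicon and the departing alkynyl carbon is protonated at once by acetic acid (protodesilylation of a silylalkyne), so that no free enolate or phenoxide arises and the retro-oxa-Michael opening of ring C that could scramble C2 is avoided.

Step 5
Reactants: 9 (2S)-2-ethynyl-5,6,7-trimethoxychroman-4-one; 10 2,3-dimethoxybuta-1,3-diene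
Product: 11 (2S)-2-(4,5-dimethoxycyclohexa-1,4-dien-1-yl)-5,6,7-trimethoxychroman-4-one
Conditions: CoBr2(dppe) (10 mol%), Zn (20 mol%), ZnI2 (20 mol%), 10 (3 equiv), CH2Cl2, rt; filtration through neutral Al2O3
Reagents that add atoms: none
Why: Zinc reduces CoBr2(dppe) to a monovalent cobalt species, ZnI2 takes up the halide, and the resulting cobalt centre binds the terminal alkyne of 9 and the s-cis diene 10; oxidative cyclisation forms C1'–C2' and gives an allyl–vinyl cobaltacycle, and reductive elimination forms C5'–C6' and releases the 1,4-cyclohexadiene. The closest known reaction type is the cobalt-catalysed neutral Diels–Alder reaction of terminal alkynes with 2,3-disubstituted buta-1,3-dienes, including oxygenated dienes. Ring B closes as a six-membered carbocycle by this intermolecular two-bond [4+2] annulation, its last bond being made by reductive elimination at cobalt. No stereocentre is formed, and C2 should keep its S configuration because the medium contains no base that could open ring C and no acid strong enough to ionise the propargylic C2–O bond. The symmetric diene leaves no regiochemical choice, the ketone and the aryl ethers are not partners for the catalyst, and the excess of diene should hold back alkyne cyclotrimerisation.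

Step 6
Reactants: 11 (2S)-2-(4,5-dimethoxycyclohexa-1,4-dien-1-yl)-5,6,7-trimethoxychroman-4-one
Product: 12 (2S)-2-(3,4-dimethoxyphenyl)-5,6,7-trimethoxychroman-4-one, (2S)-5,6,7,3',4'-pentamethoxyflavanone
Conditions: DDQ (1.05 equiv), toluene, 0 °C → rt
Reagents that add atoms: none
Why: DDQ takes a hydride from a doubly allylic CH2 of the 1,4-cyclohexadiene and the methoxy-stabilised cyclohexadienyl cation loses a proton to give the veratrole ring (dehydrogenative aromatisation), a process much faster at 0 °C than dehydrogenation of C2–C3 of the chromanone, so that with one equivalent of oxidant C2 should remain S.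

Compound list
1 | 3,4,5-trimethoxyphenol | COc1cc(O)cc(OC)c1OC | starting material
2 | 1-(6-hydroxy-2,3,4-trimethoxyphenyl)ethan-1-one | CC(=O)c1c(O)cc(OC)c(OC)c1OC | intermediate
3 | (E)-3-(dimethylamino)-1-(6-hydroxy-2,3,4-trimethoxyphenyl)prop-2-en-1-one | CN(C)/C=C/C(=O)c1c(O)cc(OC)c(OC)c1OC | intermediate
4 | 5,6,7-trimethoxy-4H-chromen-4-one | O=c1ccoc2cc(OC)c(OC)c(OC)c12 | intermediate
5 | trimethylsilylacetylene | C#C[Si](C)(C)C | starting material
6 | 4-[(tert-butyldimethylsilyl)oxy]-5,6,7-trimethoxychromenylium trifluoromethanesulfonate | CC(C)(C)[Si](C)(C)Oc1cc[o+]c2cc(OC)c(OC)c(OC)c12.[O-]S(=O)(=O)C(F)(F)F | intermediate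
7 | (2S)-4-[(tert-butyldimethylsilyl)oxy]-5,6,7-trimethoxy-2-[(trimethylsilyl)ethynyl]-2H-chromene | C[Si](C)(C)C#C[C@@H]1C=C(O[Si](C)(C)C(C)(C)C)c2c(cc(OC)c(OC)c2OC)O1 | intermediate
8 | (2S)-5,6,7-trimethoxy-2-[(trimethylsilyl)ethynyl]chroman-4-one | C[Si](C)(C)C#C[C@@H]1CC(=O)c2c(cc(OC)c(OC)c2OC)O1 | intermediate
9 | (2S)-2-ethynyl-5,6,7-trimethoxychroman-4-one | C#C[C@@H]1CC(=O)c2c(cc(OC)c(OC)c2OC)O1 | intermediate
10 | 2,3-dimethoxybuta-1,3-diene | C=C(OC)C(OC)=C | starting material
11 | (2S)-2-(4,5-dimethoxycyclohexa-1,4-dien-1-yl)-5,6,7-trimethoxychroman-4-one | COC1=C(OC)CC([C@@H]2CC(=O)c3c(cc(OC)c(OC)c3OC)O2)=CC1 | intermediate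
12 | (2S)-2-(3,4-dimethoxyphenyl)-5,6,7-trimethoxychroman-4-one | COc1ccc([C@@H]2CC(=O)c3c(cc(OC)c(OC)c3OC)O2)cc1OC | target

Total step count: 6
Longest linear sequence: 6 steps (1 → 2 → 4 → 8 → 9 → 11 → 12)

Steps most likely to fail

Step 5. The electron-rich diene may oligomerise under the zinc Lewis acid, the alkyne may cyclotrimerise, or the β-keto ether may bind the cobalt centre and stall turnover, so that ring B is not closed. The fallback sets out from chromone 4 and comes back to the route at target 12. It gives up the ring construction and brings ring B in as an arene: rhodium-catalysed enantioselective 1,4-addition (Hayashi–Miyaura reaction) of (3,4-dimethoxyphenyl)boronic acid to 4. The catalyst would be [Rh(OH)(cod)]2 with an electron-poor chiral biaryl bisphosphine of the MeO-BIPHEP family bearing 3,4,5-trifluorophenyl groups on phosphorus, its hand chosen for 2S, in toluene/H2O at room temperature. This should deliver the veratryl group to C2 and give 12 directly. No compound outside the list is formed on this way (none F0).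

Step 3. Facial selectivity may be poor because the peri methoxy group on C5 crowds the silyloxy group on C4 and distorts the cation in the ligand pocket. The fallback sets out from 4 and comes back at 8, moving stereocontrol from catalysis to resolution. The C2–alkyne bond is made without a chiral ligand (TBSOTf, CH2Cl2, 40 °C; then 5, CuI, iPr2NEt, CH2Cl2, 0 °C). This should give racemic 4-[(tert-butyldimethylsilyl)oxy]-5,6,7-trimethoxy-2-[(trimethylsilyl)ethynyl]-2H-chromene F1, hydrolysed in the same flask with 2 M HCl to racemic 5,6,7-trimethoxy-2-[(trimethylsilyl)ethynyl]chroman-4-one F2. The enantiomers of F2 are then separated by preparative chromatography on a polysaccharide chiral stationary phase, and the 2S enantiomer is 8.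

Step 4. C2 may erode through base-induced opening of ring C (retro-oxa-Michael) and reclosure if the fluoride is not fully buffered. The fallback sets out from 8 and comes back at 12; it carries the silyl group through ring construction and removes it from the arene under acid instead. The silylalkyne 8 and diene 10 are combined under the cobalt conditions of step 5, which are known to accept trimethylsilyl alkynes, to give (2S)-2-[4,5-dimethoxy-2-(trimethylsilyl)cyclohexa-1,4-dien-1-yl]-5,6,7-trimethoxychroman-4-one F3. DDQ in toluene at 0 °C should aromatise it to (2S)-2-[4,5-dimethoxy-2-(trimethylsilyl)phenyl]-5,6,7-trimethoxychroman-4-one F4. Ipso-protodesilylation with CF3CO2H in CH2Cl2 at 0 °C, favoured because silicon on C6' sits para to the C3' methoxy group, should then give 12.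

Further compounds
F0 | step 5 | none | none
F1 | step 3 | racemic 4-[(tert-butyldimethylsilyl)oxy]-5,6,7-trimethoxy-2-[(trimethylsilyl)ethynyl]-2H-chromene | C[Si](C)(C)C#CC1C=C(O[Si](C)(C)C(C)(C)C)c2c(cc(OC)c(OC)c2OC)O1
F2 | step 3 | racemic 5,6,7-trimethoxy-2-[(trimethylsilyl)ethynyl]chroman-4-one | C[Si](C)(C)C#CC1CC(=O)c2c(cc(OC)c(OC)c2OC)O1
F3 | step 4 | (2S)-2-[4,5-dimethoxy-2-(trimethylsilyl)cyclohexa-1,4-dien-1-yl]-5,6,7-trimethoxychroman-4-one | COC1=C(OC)CC([C@@H]2CC(=O)c3c(cc(OC)c(OC)c3OC)O2)=C([Si](C)(C)C)C1
F4 | step 4 | (2S)-2-[4,5-dimethoxy-2-(trimethylsilyl)phenyl]-5,6,7-trimethoxychroman-4-one | COc1cc([C@@H]2CC(=O)c3c(cc(OC)c(OC)c3OC)O2)c([Si](C)(C)C)cc1OC
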